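Ring B is cut between C7 and C8. The trans-vicinal pair on ring B, a β-isopropenyl group (C11=C12) on C7 next to an α-oxygen on C8, is the imprint of a carbonyl-ene reaction between a C8 aldehyde and a prenyl chain. In one operation the key step forms C7–C8, closes ring B onto ring A, sets C7 and C8 and creates the isopropenyl group. Its precursor is a ring A ketal holding, cis to each other, a prenyl group on C5 and a silyloxy aldehyde arm on C10. C9 is carried as its 9β epimer, equatorial in the productive chair, and is corrected afterwards by oxidation and convex-face reduction.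

Key step: step 10

Remark (numbering): eremophilane numbering is used. Ring A = C1–C5 and C10, ring B = C5–C10, C14 on C5, C15 on C4, C11–C13 the three-carbon unit on C7. β is the face of C14, C15 and H10.
Remark (C9): the chair that gives 7β,8α has C4 axial and C14 equatorial on ring B. In it a 9α ether would be axial, buried in the concave face against H4 and the α ketal oxygen, so the flipped chair leading to 7α,8β would win. The aldehyde is therefore built with a 9β oxygen, and C9 is inverted after ring closure.
Remark (C8): C8 travels as a silyl-protected primary alcohol. A C8 ester would make H9 both α to a carbonyl group and γ to the enone, which would endanger C9 during dienol ether formation.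
Assumption: the (R)-prolinol-derived oxazaborolidinium ion is taken to leave open the enal face that leads to the 4β,5β series; if the sense is opposite, its equally available antipode is used.
Assumption: enantiopure (R)-but-3-ene-1,2-diol is taken as a catalogue compound.

Step 1
Reactants: 1 (R)-but-3-ene-1,2-diol
Product: 2 (R)-3,4-bis(tert-butyldimethylsilyloxy)but-1-ene
Conditions: TBSCl (2.4 equiv), imidazole, DMF, rt
Reagents that add atoms: tert-butyldimethylsilyl chloride, CC(C)(C)[Si](C)(C)Cl
Why: Imidazole-promoted O-silylation caps both hydroxyls in one operation and leaves the allylic stereocentre, the future C9, untouched.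

Step 2
Reactants: 2 (R)-3,4-bis(tert-butyldimethylsilyloxy)but-1-ene; 3 methyl vinyl ketone
Product: 4 (R,E)-5,6-bis(tert-butyldimethylsilyloxy)hex-3-en-2-one
Conditions: second-generation Hoveyda–Grubbs catalyst, C31H38Cl2N2ORu (5 mol %), 3 (3 equiv), CH2Cl2, 40 °C
Reagents that add atoms: none
Why: Olefin cross metathesis between a hindered allylic ether and an electron-poor enone favours the cross product and gives the E-enone, and the stereocentre takes no part.

Step 3
Reactants: 4 (R,E)-5,6-bis(tert-butyldimethylsilyloxy)hex-3-en-2-one
Product: 5 (R,E)-5,6-bis(tert-butyldimethylsilyloxy)-2-(triisopropylsilyloxy)hexa-1,3-diene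
Conditions: TIPSOTf, Et3N, CH2Cl2, 0 °C
Reagents that add atoms: triisopropylsilyl triflate, CC(C)[Si](OS(=O)(=O)C(F)(F)F)(C(C)C)C(C)C
Why: Soft enolisation (silyl triflate plus amine) removes a proton of the methyl ketone and gives the cross-conjugated 2-silyloxydiene, while H9, flanked only by ether groups, is not acidic and C9 keeps its configuration.

Step 4
Reactants: 5 (R,E)-5,6-bis(tert-butyldimethylsilyloxy)-2-(triisopropylsilyloxy)hexa-1,3-diene; 6 tiglaldehyde
Product: 7 cyclohexene carbaldehyde: C5 with β-methyl C14 and α-formyl C6, C4 with β-methyl C15, C10 (H β) with the α-oriented (R)-1,2-bis(TBSO)ethyl arm C9–C8, C1=C2 as TIPS enol ether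
Conditions: oxazaborolidinium triflimide from (R)-α,α-diphenylprolinol, tri(o-tolyl)boroxine and HNTf2 (20 mol %), 6 (3 equiv), CH2Cl2, −78 → −20 °C
Reagents that add atoms: none
Why: In this catalytic enantioselective Diels–Alder reaction the silyloxy group (para) and the C10 substituent (ortho) both send C3 to the β-carbon of the enal, suprafacial addition carries the cis methyl groups of the E-enal into C4 and C5, the endo formyl group places C6 cis to the C9 arm on C10, and the catalyst fixes the absolute sense, which the allylic stereocentre (C8 anti, silyloxy inside) is expected to reinforce.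

Step 5
Reactants: 7 cyclohexene carbaldehyde
Product: 9 keto aldehyde bearing the C6–C7 acetaldehyde arm on C5 and the free C2 ketone, via methyl enol ether 8 (not isolated)
Conditions: MeOCH2PPh3Cl, KN(SiMe3)2, THF, 0 °C → rt; then 1 M aq HCl, 0 °C
Reagents that add atoms: (methoxymethyl)triphenylphosphonium chloride, COC[P+](c1ccccc1)(c1ccccc1)c1ccccc1.[Cl-]; water, O
Why: Wittig methoxymethylenation of the non-enolisable neopentyl aldehyde, then acid hydrolysis of both enol ethers (protonated far faster than alkyl TBS ethers are cleaved), adds C7 as an aldehyde and frees C2 without touching a stereocentre.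

Step 6
Reactants: 9 keto aldehyde
Product: 10 prenyl ketone (C5 α-prenyl, C2 ketone, bis-TBS arm on C10)
Conditions: i-PrPPh3I, n-BuLi, THF, 0 °C; then 9 (ylide 1.05 equiv), −78 → −20 °C
Reagents that add atoms: isopropyltriphenylphosphonium iodide, CC(C)[P+](c1ccccc1)(c1ccccc1)c1ccccc1.[I-]
Why: In this Wittig olefination the non-stabilised ylide, kept close to one equivalent at low temperature, reacts with the unhindered aldehyde much faster than with the ketone and completes the prenyl arm.

Step 7
Reactants: 10 prenyl ketone
Product: 11 C2 ethylene ketal of 10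
Conditions: (TMSOCH2)2, TMSOTf (5 mol %), CH2Cl2, −78 → −20 °C; pyridine quench
Reagents that add atoms: 1,2-bis(trimethylsilyloxy)ethane, C[Si](C)(C)OCCO[Si](C)(C)C
Why: Aprotic silyl-transfer ketalisation at low temperature protects C2 without harming the silyl ethers or the trisubstituted alkene, and the ketal later tells C2 from the C9 ketone.

Step 8
Reactants: 11 C2 ethylene ketal
Product: 12 primary C8 alcohol (9β-OTBS retained)
Conditions: HF·pyridine, pyridine, THF, 0 °C
Reagents that add atoms: none
Why: Selective desilylation works because buffered HF cleaves the unhindered primary TBS ether well before the flanked secondary one, and the acidic fluoride medium avoids silyl migration.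

Step 9
Reactants: 12 primary C8 alcohol
Product: 13 ene precursor: ring A ketal with β-methyl and α-prenyl on C5, β-methyl on C4, and the (R)-CH(OTBS)CHO arm on C10 (H β)
Conditions: Dess–Martin periodinane, NaHCO3, CH2Cl2, 0 °C → rt
Reagents that add atoms: none
Why: Buffered Dess–Martin oxidation gives the α-silyloxy aldehyde under non-epimerising conditions and leaves alkene, ketal and silyl ether alone.

Step 10
Reactants: 13 ene precursor
Product: 15 cis-fused decalin with 7β-isopropenyl 8α-hydroxy 9β-TBSO 10βH and the C2 ketal, via chloromethylaluminium alkoxide 14 (not isolated)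
Conditions: Me2AlCl (1.5 equiv), CH2Cl2 (0.01 M), −78 → −40 °C; aq potassium sodium tartrate
Reagents that add atoms: none
Why: Me2AlCl binds the C8 aldehyde oxygen, C7 of the prenyl alkene attacks C8 while a hydrogen of a C11 methyl group passes to O8 through a six-membered array, and the alcohol complex loses methane to give alkoxide 14, which removes the proton source for alkene isomerisation. The closest known reaction is the type 1 intramolecular carbonyl-ene cyclisation of citronellal to isopulegol. Ring B closes as a six-membered ring in an exo,exo mode, with both the C8=O and the C7=C11 π bonds left outside the new ring, between arms that ring A already holds cis on C5 and C10. C7 and C8 are set by a chair with C4 axial and C14 equatorial on the forming ring, in which the alkene on C7, the aluminium-bound oxygen on C8 and the 9β-silyloxy group are all equatorial, so that isopropenyl comes out β and hydroxyl α, trans to each other. The C9 stereocentre selects this chair, because there its C–O bond lies anti to the forming bond, whereas the flipped chair would make it axial and syn to C14. The step needs aldehyde-over-ketal chemoselectivity and no chelation, which are secured by the low temperature, by fewer than two equivalents of a mild proton-scavenging Lewis acid and by the bulky, poorly donating silyl ether.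

Step 11
Reactants: 15 ene product
Product: 16 8α-acetate
Conditions: Ac2O, DMAP (cat.), pyridine, rt
Reagents that add atoms: acetic anhydride, CC(=O)OC(C)=O
Why: DMAP-catalysed acetylation meets a single free hydroxyl, the equatorial C8 alcohol.

Step 12
Reactants: 16 8α-acetate
Product: 17 8α-acetoxy-9β-alcohol
Conditions: Bu4NF, AcOH (1:1), THF, rt → 40 °C
Reagents that add atoms: none
Why: Fluoride-mediated desilylation buffered with acetic acid stays non-basic, so the acetate should neither migrate nor be cleaved, and the ketal is inert.

Step 13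
Reactants: 17 8α-acetoxy-9β-alcohol
Product: 18 8α-acetoxy-9-ketone
Conditions: Dess–Martin periodinane, NaHCO3, CH2Cl2, 0 °C → rt
Reagents that add atoms: none
Why: Dess–Martin oxidation is neutral, and C10 and C8 should hold because a trans ring fusion would force the 7β-isopropenyl group syn-axial to C14 and an 8β-acetate would be axial.

Step 14
Reactants: 18 8α-acetoxy-9-ketone
Product: 19 8α-acetoxy-9α-alcohol
Conditions: LiBH(s-Bu)3, THF, −78 °C; AcOH quench at −78 °C
Reagents that add atoms: none
Why: In this diastereoselective reduction of a cyclohexanone by a bulky borohydride the α face of C9 lies in the concave fold and is blocked by axial C4, so hydride enters from the convex β face (equatorial attack) and gives the axial 9α alcohol, while the ketal shields C2 and the acetate survives at −78 °C.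

Step 15
Reactants: 19 8α-acetoxy-9α-alcohol; 20 tiglic acid
Product: 21 C2 ethylene ketal of the target (8α-acetate, 9α-tiglate)
Conditions: 20, 2,4,6-Cl3C6H2COCl, Et3N, toluene, rt; then 19, DMAP, toluene, rt → 60 °C
Reagents that add atoms: none
Why: In the Yamaguchi esterification the mixed anhydride and DMAP generate an acylpyridinium ion reactive enough for the hindered axial hydroxyl, the E-tiglate is the stable alkene isomer, and the acetate already sits on the favoured equatorial oxygen.

Step 16
Reactants: 21 C2 ethylene ketal of the target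
Product: 22 target, 8α-acetoxy-9α-tigloyloxy-10βH-eremophil-11-en-2-one
Conditions: 1 M aq HCl, THF, rt
Reagents that add atoms: water, O
Why: Acid-catalysed ketal hydrolysis is tolerated by both esters and by the 1,1-disubstituted alkene, and no stereocentre is α to the liberated C2 ketone.

Compound list
1 | (R)-but-3-ene-1,2-diol | C=C[C@@H](O)CO | starting material
2 | (R)-3,4-bis(tert-butyldimethylsilyloxy)but-1-ene | C=C[C@@H](O[Si](C)(C)C(C)(C)C)CO[Si](C)(C)C(C)(C)C | intermediate
3 | methyl vinyl ketone | C=CC(C)=O | starting material
4 | (R,E)-5,6-bis(tert-butyldimethylsilyloxy)hex-3-en-2-one | CC(=O)/C=C/[C@@H](O[Si](C)(C)C(C)(C)C)CO[Si](C)(C)C(C)(C)C | intermediate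
5 | (R,E)-5,6-bis(tert-butyldimethylsilyloxy)-2-(triisopropylsilyloxy)hexa-1,3-diene | C=C(O[Si](C(C)C)(C(C)C)C(C)C)/C=C/[C@@H](O[Si](C)(C)C(C)(C)C)CO[Si](C)(C)C(C)(C)C | intermediate
6 | tiglaldehyde, (E)-2-methylbut-2-enal | C/C=C(\C)C=O | starting material
7 | Diels–Alder adduct: 5α-formyl, 4β,5β-dimethyl, 10βH, (9R)-8,9-bis(TBSO) arm on C10, C1=C2 TIPS enol ether | O=C[C@@]1(C)[C@H](C=C(O[Si](C(C)C)(C(C)C)C(C)C)C[C@@H]1C)[C@@H](O[Si](C)(C)C(C)(C)C)CO[Si](C)(C)C(C)(C)C | intermediate
8 | methyl enol ether of the homologated aldehyde (E/Z mixture at C6=C7), not isolated | COC=C[C@@]1(C)[C@H](C=C(O[Si](C(C)C)(C(C)C)C(C)C)C[C@@H]1C)[C@@H](O[Si](C)(C)C(C)(C)C)CO[Si](C)(C)C(C)(C)C | intermediate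
9 | keto aldehyde: C2 ketone, C7 aldehyde on the C5 α-arm | O=CC[C@@]1(C)[C@H](CC(=O)C[C@@H]1C)[C@@H](O[Si](C)(C)C(C)(C)C)CO[Si](C)(C)C(C)(C)C | intermediate
10 | prenyl ketone | CC(C)=CC[C@@]1(C)[C@H](CC(=O)C[C@@H]1C)[C@@H](O[Si](C)(C)C(C)(C)C)CO[Si](C)(C)C(C)(C)C | intermediate
11 | prenyl ketal, bis-TBS ether | CC(C)=CC[C@@]1(C)[C@H](CC2(OCCO2)C[C@@H]1C)[C@@H](O[Si](C)(C)C(C)(C)C)CO[Si](C)(C)C(C)(C)C | intermediate
12 | primary C8 alcohol, 9β-OTBS | CC(C)=CC[C@@]1(C)[C@H](CC2(OCCO2)C[C@@H]1C)[C@@H](O[Si](C)(C)C(C)(C)C)CO | intermediate
13 | ene precursor: ring A ketal, C5 prenyl, C10 (R)-silyloxy aldehyde arm | CC(C)=CC[C@@]1(C)[C@H](CC2(OCCO2)C[C@@H]1C)[C@@H](O[Si](C)(C)C(C)(C)C)C=O | intermediate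
14 | chloromethylaluminium alkoxide of 15, not isolated | C=C(C)[C@H]1C[C@@]2(C)[C@H](CC3(OCCO3)C[C@@H]2C)[C@@H](O[Si](C)(C)C(C)(C)C)[C@@H]1O[Al](C)Cl | intermediate
15 | ene product: cis-decalin, 7β-isopropenyl, 8α-OH, 9β-OTBS, C2 ketal | C=C(C)[C@H]1C[C@@]2(C)[C@H](CC3(OCCO3)C[C@@H]2C)[C@@H](O[Si](C)(C)C(C)(C)C)[C@@H]1O | intermediate
16 | 8α-acetate, 9β-OTBS | C=C(C)[C@H]1C[C@@]2(C)[C@H](CC3(OCCO3)C[C@@H]2C)[C@@H](O[Si](C)(C)C(C)(C)C)[C@@H]1OC(C)=O | intermediate
17 | 8α-acetoxy-9β-alcohol | C=C(C)[C@H]1C[C@@]2(C)[C@H](CC3(OCCO3)C[C@@H]2C)[C@@H](O)[C@@H]1OC(C)=O | intermediate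
18 | 8α-acetoxy-9-ketone | C=C(C)[C@H]1C[C@@]2(C)[C@H](CC3(OCCO3)C[C@@H]2C)C(=O)[C@@H]1OC(C)=O | intermediate
19 | 8α-acetoxy-9α-alcohol | C=C(C)[C@H]1C[C@@]2(C)[C@H](CC3(OCCO3)C[C@@H]2C)[C@H](O)[C@@H]1OC(C)=O | intermediate
20 | tiglic acid, (E)-2-methylbut-2-enoic acid | C/C=C(\C)C(=O)O | starting material
21 | 8α-acetoxy-9α-tigloyloxy C2 ketal | C=C(C)[C@H]1C[C@@]2(C)[C@H](CC3(OCCO3)C[C@@H]2C)[C@H](OC(=O)/C(C)=C/C)[C@@H]1OC(C)=O | intermediate
22 | 8α-acetoxy-9α-tigloyloxy-10βH-eremophil-11-en-2-one (CNP0204573.1) | C=C(C)[C@H]1C[C@@]2(C)[C@H](CC(=O)C[C@@H]2C)[C@H](OC(=O)/C(C)=C/C)[C@@H]1OC(C)=O | target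

Total step count: 16. Longest linear sequence: 16 steps (from 1).

Steps most likely to fail

Step 10. The closure may leak through the flipped chair, or the aluminium Lewis acid may ionise the ketal or add a methyl group to the aldehyde. The fallback makes the same C7–C8 bond under neutral conditions by an intramolecular Nozaki–Hiyama–Kishi-type allylation. It sets out from 11. Ene-type chlorination of the prenyl group (Ca(OCl)2, solid CO2, CH2Cl2–H2O, 0 °C) would give the transposed secondary allylic chloride F1, whose C7 epimers are of no consequence. Selective release of the primary hydroxyl (HF·pyridine, pyridine, THF) would give the primary alcohol F2, and Dess–Martin oxidation the chloro aldehyde F3. CrCl2 (divalent chromium) in THF at high dilution would form the allylchromium species with the metal on C12. This species adds through C7 to the aldehyde in a chair-like cyclic transition state with the same all-equatorial preference, and the fallback returns to the route at 15.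

Step 4. The trisubstituted enal may react sluggishly, so that silyl-transfer (aldol-type) addition of the dienol ether competes and facial control erodes. The fallback moves construction of the quaternary centre out of the cycloaddition. It sets out from 5, which would react with the less hindered (E)-crotonaldehyde under the same type of oxazaborolidinium catalysis to give the endo C5–H aldehyde F4. α-Methylation of its potassium enolate (KOt-Bu, CH3I, THF, −78 → 0 °C) should occur on the β face, anti to the bulky C10 arm, and the fallback returns to the route at 7.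

Step 15. Acylation of the concave axial hydroxyl may be so slow that the neighbouring acetate has time to migrate, after which the freed equatorial oxygen would be acylated instead. The fallback reverses the order of the two acylations. It sets out from 19. Methanolysis (K2CO3, MeOH) would give the 8α,9α-diol F5. Selective silylation of the far more accessible equatorial hydroxyl (TESCl, imidazole, CH2Cl2, 0 °C) would give the 8-O-triethylsilyl ether F6. Yamaguchi esterification with 20 under forcing conditions, now with no acyl group able to migrate, would give the 9-tiglate F7. Aqueous HCl in THF would remove the silyl ether and the ketal together to give the hydroxy ketone F8, which is acetylated at once (Ac2O, pyridine, DMAP). The fallback returns to the route at 22.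

Further compounds
F1 | step 10 | transposed allylic chloride (C7–Cl, C11=C12), bis-TBS ketal | C=C(C)C(Cl)C[C@@]1(C)[C@H](CC2(OCCO2)C[C@@H]1C)[C@@H](O[Si](C)(C)C(C)(C)C)CO[Si](C)(C)C(C)(C)C
F2 | step 10 | allylic chloride with free C8 alcohol | C=C(C)C(Cl)C[C@@]1(C)[C@H](CC2(OCCO2)C[C@@H]1C)[C@@H](O[Si](C)(C)C(C)(C)C)CO
F3 | step 10 | chloro aldehyde | C=C(C)C(Cl)C[C@@]1(C)[C@H](CC2(OCCO2)C[C@@H]1C)[C@@H](O[Si](C)(C)C(C)(C)C)C=O
F4 | step 4 | crotonaldehyde adduct, C5–H aldehyde (5α-formyl, 4β-methyl, 10βH) | O=C[C@H]1[C@H](C=C(O[Si](C(C)C)(C(C)C)C(C)C)C[C@@H]1C)[C@@H](O[Si](C)(C)C(C)(C)C)CO[Si](C)(C)C(C)(C)C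
F5 | step 15 | 8α,9α-diol, C2 ketal | C=C(C)[C@H]1C[C@@]2(C)[C@H](CC3(OCCO3)C[C@@H]2C)[C@H](O)[C@@H]1O
F6 | step 15 | 8α-O-triethylsilyl ether, 9α-alcohol | C=C(C)[C@H]1C[C@@]2(C)[C@H](CC3(OCCO3)C[C@@H]2C)[C@H](O)[C@@H]1O[Si](CC)(CC)CC
F7 | step 15 | 8α-O-triethylsilyl ether, 9α-tiglate | C=C(C)[C@H]1C[C@@]2(C)[C@H](CC3(OCCO3)C[C@@H]2C)[C@H](OC(=O)/C(C)=C/C)[C@@H]1O[Si](CC)(CC)CC
F8 | step 15 | 8α-hydroxy-9α-tigloyloxy C2 ketone | C=C(C)[C@H]1C[C@@]2(C)[C@H](CC(=O)C[C@@H]2C)[C@H](OC(=O)/C(C)=C/C)[C@@H]1O
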